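## Structural features

The target joins two 3-arylchroman (isoflavan) units: the upper one is benzo ring A fused to pyran ring C with the 2-hydroxy-4-methoxyphenyl ring B on C3; the lower one is benzo ring F fused to pyran ring E with the central ring D on its C3'. Ring D is the hinge: D1 is bonded to C4 of ring C, D2 carries methoxy, D4 carries hydroxyl and D5 is bonded to C3'. There are three stereocentres: C3 and C4 are adjacent and trans, (3S,4R), while C3' is (S) and is insulated from them by ring D. C4 is a diarylmethine between two electron-rich arenes, so its C–H bond is doubly benzylic and easily ionised or deprotonated. The fragile groups are the four free phenols on resorcinol-type rings, which are sensitive to air and electrophiles, and the two aryl methyl ethers that must outlast deprotection. The real difficulty is to build the crowded C4 centre trans to ring B, with the bond to ring A at the right carbon, while two remote C3-type centres are held in one absolute sense. The key step exploits that a cation at C4 is stabilised by the D4 oxygen (para to D1) and the D2 methoxy (ortho), while C4a is para to the C7 oxygen and ortho to O1, so a ring A ether tethered through O1–C2–C3 can close ring C by forming C4–C4a.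

## Logic of the disconnections

29 ⇒ 28 ⇒ 27. Three O–benzyl bonds and one O–silicon bond are cut; no skeletal bond changes. The phenols must be masked through organolithium, boron enolate, Mitsunobu and Lewis acid chemistry. The ring B oxygen could reach a C4 cation through a five-membered ring, so it carries a bulky, weakly nucleophilic silyl group; the others are benzyl ethers. The forward demand is that desilylation comes first, so that the free tetraphenol never meets base, and that hydrogenolysis spares the pyran C–O bonds and the methyl ethers.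

27 ⇒ 25. The C4–C4a bond is cut, which opens ring C and removes the C4 stereocentre. What remains is an acyclic chain with one controlling centre at C3 and a hydroxyl at C4. The forward step must ionise C4 under conditions that leave benzyl and silyl ethers intact, close faster than C3 can lose its proton, attack ring A para to its benzyloxy group, and relay C3 to C4.

25 ⇒ 23 + 24. The C2–O1 ether bond is cut. This releases ring A as a simple phenol and leaves a diol with a primary and a hindered secondary benzylic hydroxyl. The forward etherification must touch only the primary hydroxyl and must not ionise C4.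

23 ⇒ 22 ⇒ 8 + 20. After C2 is raised to the acyl level, the C3–C4 bond is cut. An auxiliary-controlled aldol sets C3 absolutely and delivers the C4 hydroxyl directly. No intermediate then carries a carbonyl at C4 beside the C3–H while an aryloxy group sits on C2, a combination that invites epimerisation and β-elimination. The molecule falls into the two-carbon ring B unit and the complete lower half. The forward demand is that a hindered arylacetyl enolate adds to a hindered, electron-rich aldehyde, and that the reduction does not trigger retro-aldol cleavage.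

8 ⇒ 5 + 6, then 5 ⇒ 3 ⇒ 2 ⇒ 1. The N–acyl bond is cut, then the bond between the benzylic carbon and the carboxyl carbon (a one-carbon homologation), then O–silicon. The gain is a commercial benzaldehyde. The silyl ether must survive the homologation, which is why the sequence is non-basic once the ylide has been consumed.

20 ⇒ 18. The D1–formyl bond is cut. The bromine at D1 comes with the starting material because electrophilic substitution could not tell D1 from the equally activated C6' of ring F. The forward demand is a halogen–lithium exchange that outruns deprotonation of the benzyl ethers.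

18 ⇒ 17. The C3'–H and C4'–H bonds are removed to give the C3'=C4' alkene. C3' is the only stereocentre of the lower half and has no neighbour to induce it, so a catalyst must set it. The catalyst must read the faces of an alkene with an ortho-substituted aryl group and leave C–Br and O–benzyl alone.

17 ⇒ 16 ⇒ 15 ⇒ 12 + 13, then 12 ⇒ 10 ⇒ 9. The O1'–C2' ether bond is cut, the allylic alcohol is traced to a lactone, and the lactone is cut at C3'=C4' and at the acyl C–O bond. The nitrile carbon is then removed and the benzyl group taken off. The gain is two commercial benzaldehydes. The lactone guarantees the Z geometry needed for ring E closure; bromine and benzyl ethers must survive hydride reduction.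

## Other disconnections considered

Alternative 1: The cut runs through C3–C4 and O1–C2 of ring C. Forward, sulfone A2 (a ring A phenol whose benzylic carbon bears ring D with the complete lower chroman and an arylsulfonyl group) would release o-quinone methide A3 under mild base. Arylacetaldehyde A4, activated as its enamine by a chiral secondary amine, would add to the methide carbon of A3 to form C3–C4, and the phenoxide would close on the aldehyde carbon to give chroman-2-ol A1. A1 would still need ionic reduction at C2 before hydrogenolysis.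
- In its favour: C4 is fixed under catalyst control in the C–C bond-forming event, and C3, being α to a masked aldehyde, can settle trans. All four phenols can be benzyl ethers because no cation sits near the ring B oxygen. A2 could come in one condensation from 20, 24 and a sulfinic acid.
- Against it here: the established scope of this annulation rests on unbranched aliphatic aldehydes. A4 would give a conjugated, hindered enamine that is prone to self-condensation. A3 carries a bulky, strongly donating aryl group on the methide carbon, which lowers its electrophilicity and crowds the catalyst. The lactol adds a Lewis acid deoxygenation.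
- Comparison: both plans place an arene-stabilised electrophile at C4, but this one makes C3–C4 where the chosen plan makes C4–C4a from a C3 centre already secured. Mechanistically it relies on catalyst face control, the chosen plan on 1,2-induction. On step count it is the better by about three steps (no acid, imide, reduction or silyl removal), and it is also the better in needing no stoichiometric auxiliary. The chosen plan is the stronger on precedent for each individual step.

Alternative 2: The cut is O1–C8a. In alcohol A6, C4 carries two identical 4-benzyloxy-2-bromophenyl groups and is not yet stereogenic. The C2 alkoxide, bound to copper (CuI, a phenanthroline ligand, Cs2CO3), would displace bromide from one of the two diastereotopic rings; the choice, steered by C3, would create C4 and ring C in chroman A5.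
- In its favour: no carbocation is involved, so proton loss from C3 and hydride shifts cannot occur; on this point it is the better of the two plans. Intramolecular Ullmann etherification is dependable, and C3 of A6 could be set by the same auxiliary chemistry.
- Against it here: the aryl group left on C4 of A5 is not ring D. It has bromine where the D2 methoxy belongs and hydrogen at D5. After the key step the bromine must become methoxy, and the whole lower chroman with its C3' centre must be grafted onto D5 in competition with equally activated positions on rings A and B. The selection between the two aryl groups depends only on a pseudo-equatorial versus pseudo-axial preference in the ring-forming transition state.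
- Comparison: it equals the chosen plan in taking C4 from C3. Mechanistically it is a metal-mediated C–O coupling instead of a cationic C–C closure. On step economy it is clearly longer, because ring D must be rebuilt after cyclisation, whereas the chosen plan brings ring D complete.

Alternative 3: Ring D is taken apart along D1–D6, D1–D2, D3–D4 and D4–D5. Forward, diazo enone A8 has its diazo carbon bonded to C4 of a finished upper chroman and its enone terminus bonded to C3' of a finished lower chroman. Photochemical Wolff rearrangement, [2+2] cycloaddition with methoxyacetylene A9, four-electron ring opening and six-electron closure would give phenol A7, with D4 free and D2 as the methyl ether.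
- In its favour: the oxygen pattern of ring D is fixed by the mechanism; on this regiochemical point it is the equal of the chosen plan, which takes the pattern from 9. The two chroman halves are joined very late, which is the better convergence. Conditions are neutral.
- Against it here: A8 needs an upper chroman with a diazo ketone chain at C4 trans to ring B, and a lower chroman with an (E)-enone at C3' whose γ-hydrogen is open to vinylogous enolisation. In the carbene stage a 1,2-hydrogen shift from C4–H competes with vinyl migration. A9 is volatile and unstable. The key step creates none of the three stereocentres.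
- Comparison: structurally it builds ring D last, whereas the chosen plan uses ring D as the cation-stabilising group. Mechanistically it is a pericyclic cascade against an ionic closure. On step economy it is longer, since both halves need their own stereocontrolled syntheses plus a diazo transfer.

Key step: step 15

Remark on the chemistry: the sense of induction of the iridium catalyst in step 10 is assumed to follow that of 3-aryl-2H-chromenes without the ortho substituent; if it is opposite, the enantiomeric ligand is used.

## Route

Step 1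
Reactants: 1 2-hydroxy-4-methoxybenzaldehyde
Product: 2 4-methoxy-2-(triisopropylsilyloxy)benzaldehyde
Conditions: i-Pr3SiCl, imidazole, DMF, rt
Reagents that add atoms: triisopropylsilyl chloride, CC(C)[Si](Cl)(C(C)C)C(C)C
Why: Silylation of a phenol; the bulky silyl ether is chosen now because this oxygen must stay non-nucleophilic in step 15.

Step 2
Reactants: 2 4-methoxy-2-(triisopropylsilyloxy)benzaldehyde
Product: 3 4-methoxy-1-(2-methoxyvinyl)-2-(triisopropylsilyloxy)benzene (E/Z mixture)
Conditions: MeOCH2PPh3Cl, NaN(SiMe3)2, THF, 0 °C; then 2, 0 °C to rt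
Reagents that add atoms: (methoxymethyl)triphenylphosphonium chloride, COC[P+](c1ccccc1)(c1ccccc1)c1ccccc1.[Cl-]
Why: Wittig methoxymethylenation of a non-enolisable aldehyde; the base is consumed before the silyl ether is exposed, and the alkene geometry is irrelevant.

Step 3
Reactants: 3 4-methoxy-1-(2-methoxyvinyl)-2-(triisopropylsilyloxy)benzene
Product: 5 [4-methoxy-2-(triisopropylsilyloxy)phenyl]acetic acid, via arylacetaldehyde 4 (not isolated)
Conditions: 2 M HCl, THF, 40 °C; crude aldehyde then NaClO2, NaH2PO4, 2-methyl-2-butene, t-BuOH/H2O, 0 °C to rt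
Reagents that add atoms: water, O; sodium chlorite, [Na+].[O-]Cl=O
Why: Enol ether hydrolysis followed by Pinnick oxidation; the aryl silyl ether tolerates dilute acid and buffered chlorite, and the alkene scavenger keeps hypochlorous acid off the electron-rich ring.

Step 4
Reactants: 5 [4-methoxy-2-(triisopropylsilyloxy)phenyl]acetic acid; 6 (R)-4-benzyl-1,3-oxazolidin-2-one
Product: 8 (R)-4-benzyl-3-{[4-methoxy-2-(triisopropylsilyloxy)phenyl]acetyl}-1,3-oxazolidin-2-one, via mixed pivalic anhydride 7 (not isolated)
Conditions: t-BuCOCl, Et3N, THF, −20 °C; then LiCl, 6, −20 °C to rt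
Reagents that add atoms: none
Why: N-acylation of the oxazolidinone through the mixed anhydride; the hindered pivaloyl carbonyl directs attack to the arylacetyl carbonyl.

Step 5
Reactants: 9 5-bromo-2-hydroxy-4-methoxybenzaldehyde
Product: 10 2-(benzyloxy)-5-bromo-4-methoxybenzaldehyde
Conditions: BnBr, K2CO3, DMF, rt
Reagents that add atoms: benzyl bromide, BrCc1ccccc1
Why: Williamson etherification of the phenol that becomes the D4 oxygen; the bromine at the future D1 is untouched.

Step 6
Reactants: 10 2-(benzyloxy)-5-bromo-4-methoxybenzaldehyde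
Product: 12 [2-(benzyloxy)-5-bromo-4-methoxyphenyl]acetonitrile, via tosylvinyl formamide 11 (not isolated)
Conditions: TosMIC, t-BuOK, DME, −40 °C; then MeOH, reflux
Reagents that add atoms: p-toluenesulfonylmethyl isocyanide, Cc1ccc(S(=O)(=O)C[N+]#[C-])cc1
Why: Van Leusen reductive cyanation; low-temperature addition with excess base avoids the oxazole pathway, and methanolysis then expels sulfinate and methyl formate to give the homologous nitrile.

Step 7
Reactants: 12 [2-(benzyloxy)-5-bromo-4-methoxyphenyl]acetonitrile; 13 4-(benzyloxy)-2-hydroxybenzaldehyde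
Product: 15 7-(benzyloxy)-3-[2-(benzyloxy)-5-bromo-4-methoxyphenyl]-2H-chromen-2-one, via 2-iminochromene 14 (not isolated)
Conditions: t-BuOK, DMF, 60 °C; then 2 M HCl, THF, 60 °C
Reagents that add atoms: water, O
Why: Knoevenagel condensation places the nitrile cis to the phenoxide, which adds to it (Pinner-type closure); acid hydrolysis of the imine gives the 3-arylcoumarin with rings D, E and F connected.

Step 8
Reactants: 15 7-(benzyloxy)-3-[2-(benzyloxy)-5-bromo-4-methoxyphenyl]-2H-chromen-2-one
Product: 16 5-(benzyloxy)-2-{(Z)-2-[2-(benzyloxy)-5-bromo-4-methoxyphenyl]-3-hydroxyprop-1-en-1-yl}phenol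
Conditions: i-Bu2AlH (4 equiv), CH2Cl2, −78 to 0 °C; aq. potassium sodium tartrate
Reagents that add atoms: none
Why: 1,2-Reduction of the lactone through the lactol to the allylic alcohol; the Z geometry is inherited from the ring, and the aryl bromide and benzyl ethers are inert to the aluminium hydride at low temperature.

Step 9
Reactants: 16 5-(benzyloxy)-2-{(Z)-2-[2-(benzyloxy)-5-bromo-4-methoxyphenyl]-3-hydroxyprop-1-en-1-yl}phenol
Product: 17 7-(benzyloxy)-3-[2-(benzyloxy)-5-bromo-4-methoxyphenyl]-2H-chromene
Conditions: PPh3, DIAD, THF, 0 °C to rt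
Reagents that add atoms: none
Why: Intramolecular Mitsunobu etherification; the primary allylic alcohol is activated and the cis-disposed phenol closes ring E as the 2H-chromene.

Step 10
Reactants: 17 7-(benzyloxy)-3-[2-(benzyloxy)-5-bromo-4-methoxyphenyl]-2H-chromene
Product: 18 (3S)-7-(benzyloxy)-3-[2-(benzyloxy)-5-bromo-4-methoxyphenyl]chroman
Conditions: H2 (50 bar), [Ir(cod)((R)-t-Bu-PHOX)]BArF (2 mol %), CH2Cl2, rt
Reagents that add atoms: none
Why: Asymmetric hydrogenation of a 3-aryl-2H-chromene by a cationic monovalent iridium phosphine–oxazoline complex, a known way to isoflavans; the catalyst selects the alkene face and sets C3' as (S), and it does not cleave C–Br or O–benzyl bonds.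

Step 11
Reactants: 18 (3S)-7-(benzyloxy)-3-[2-(benzyloxy)-5-bromo-4-methoxyphenyl]chroman
Product: 20 4-(benzyloxy)-5-[(3S)-7-(benzyloxy)chroman-3-yl]-2-methoxybenzaldehyde, via aryllithium 19 (not isolated)
Conditions: n-BuLi, THF, −78 °C; DMF, −78 to 0 °C; H2O
Reagents that add atoms: N,N-dimethylformamide, CN(C)C=O
Why: Bromine–lithium exchange, fast at −78 °C and assisted by the ortho methoxy group, followed by formylation; C3' is not acidic enough to be touched.

Step 12
Reactants: 8 (R)-4-benzyl-3-{[4-methoxy-2-(triisopropylsilyloxy)phenyl]acetyl}-1,3-oxazolidin-2-one; 20 4-(benzyloxy)-5-[(3S)-7-(benzyloxy)chroman-3-yl]-2-methoxybenzaldehyde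
Product: 22 (4R)-4-benzyl-3-[(2R,3R)-3-{4-(benzyloxy)-5-[(3S)-7-(benzyloxy)chroman-3-yl]-2-methoxyphenyl}-3-hydroxy-2-[4-methoxy-2-(triisopropylsilyloxy)phenyl]propanoyl]-1,3-oxazolidin-2-one, via boron enolate 21 (not isolated)
Conditions: Bu2BOTf, i-Pr2NEt, CH2Cl2, 0 °C; 20, −78 to 0 °C; pH 7 buffer, MeOH, 30% H2O2, 0 °C
Reagents that add atoms: none
Why: Evans syn aldol; the Z boron enolate reacts through a chair transition state on the face away from the auxiliary benzyl group, which sets the α-carbon (the future C3) as 2R, and the carbinol configuration (3R) is a by-product that the cyclisation later overrides or uses.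

Step 13
Reactants: 22 aldol adduct
Product: 23 (1R,2S)-1-{4-(benzyloxy)-5-[(3S)-7-(benzyloxy)chroman-3-yl]-2-methoxyphenyl}-2-[4-methoxy-2-(triisopropylsilyloxy)phenyl]propane-1,3-diol
Conditions: LiBH4, THF, MeOH (1 equiv), 0 °C
Reagents that add atoms: none
Why: Reductive removal of the auxiliary from a β-hydroxy imide; no enolisable carbonyl remains, so the centre is configurationally safe (its descriptor changes from R to S only because the CIP priorities change), and 6 is recovered.

Step 14
Reactants: 23 diol; 24 3-(benzyloxy)phenol
Product: 25 (1R,2S)-3-[3-(benzyloxy)phenoxy]-1-{4-(benzyloxy)-5-[(3S)-7-(benzyloxy)chroman-3-yl]-2-methoxyphenyl}-2-[4-methoxy-2-(triisopropylsilyloxy)phenyl]propan-1-ol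
Conditions: PPh3, DIAD, toluene, 0 °C to rt
Reagents that add atoms: none
Why: Mitsunobu etherification; the primary hydroxyl is activated far faster than the hindered secondary benzylic one, and no stereocentre takes part.

Step 15
Reactants: 25 acyclic carbinol
Product: 27 (3S,4R)-7-(benzyloxy)-4-{4-(benzyloxy)-5-[(3S)-7-(benzyloxy)chroman-3-yl]-2-methoxyphenyl}-3-[4-methoxy-2-(triisopropylsilyloxy)phenyl]chroman, via benzylic cation 26 (not isolated)
Conditions: Sc(OTf)3 (10 mol %), CH2Cl2/MeNO2 (4:1, 0.01 M), 4 Å MS, −20 °C to rt
Reagents that add atoms: none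
Why: Sc(OTf)3 ionises the C4 hydroxyl to cation 26, stabilised by the para benzyloxy (D4) and ortho methoxy (D2) groups of ring D; the tethered ring A ether attacks through the carbon para to its benzyloxy group and ortho to the ether oxygen, and proton loss restores aromaticity. The closest known reaction type is the intramolecular Friedel–Crafts cycloalkylation of 3-aryloxy-1-arylpropan-1-ols to 4-arylchromans. Ring C closes as a six-membered ring by electrophilic aromatic substitution, with both the cationic carbon C4 and the attacked carbon C4a inside the new ring. C4 is set by 1,2-induction from C3: in the chair-like transition state ring B on C3 and ring D on C4 are both pseudo-equatorial, which gives the trans (3S,4R) chroman; this is also expected to be the more stable isomer. The (1R) carbinol of 25 would give the same (4R) centre by backside displacement, so the ionisation and displacement extremes of the mechanism converge. The step needs regioselectivity on ring A, secured by steric shielding of the position between the two oxygens; it needs the ring B oxygen to stay out, secured by the bulky silyl ether; and it needs C3 to survive, secured by fast six-ring closure at low temperature and high dilution, which should outpace proton loss from C3 and intermolecular alkylation.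

Step 16
Reactants: 27 protected target
Product: 28 2-[(3S,4R)-7-(benzyloxy)-4-{4-(benzyloxy)-5-[(3S)-7-(benzyloxy)chroman-3-yl]-2-methoxyphenyl}chroman-3-yl]-5-methoxyphenol
Conditions: Bu4NF, AcOH, THF, 0 °C
Reagents that add atoms: none
Why: Fluoride cleavage of the aryl silyl ether; acetic acid buffering keeps the medium from becoming basic enough to disturb the doubly benzylic C4–H.

Step 17
Reactants: 28 tri-O-benzyl phenol
Product: 29 (3S,4R)-4-{4-hydroxy-5-[(3S)-7-hydroxychroman-3-yl]-2-methoxyphenyl}-3-(2-hydroxy-4-methoxyphenyl)chroman-7-ol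
Conditions: H2 (1 atm), Pd/C (10%), THF/MeOH, rt
Reagents that add atoms: none
Why: Hydrogenolysis of three aryl benzyl ethers under neutral conditions; the pyran C–O bonds are not benzylic on the carbon side, and no stereocentre is affected.

## Compound list

1 | 2-hydroxy-4-methoxybenzaldehyde | COc1ccc(C=O)c(O)c1 | starting material
2 | 4-methoxy-2-(triisopropylsilyloxy)benzaldehyde | COc1ccc(C=O)c(O[Si](C(C)C)(C(C)C)C(C)C)c1 | intermediate
3 | 4-methoxy-1-(2-methoxyvinyl)-2-(triisopropylsilyloxy)benzene (E/Z mixture) | COC=Cc1ccc(OC)cc1O[Si](C(C)C)(C(C)C)C(C)C | intermediate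
4 | [4-methoxy-2-(triisopropylsilyloxy)phenyl]acetaldehyde (not isolated) | O=CCc1ccc(OC)cc1O[Si](C(C)C)(C(C)C)C(C)C | intermediate
5 | [4-methoxy-2-(triisopropylsilyloxy)phenyl]acetic acid | OC(=O)Cc1ccc(OC)cc1O[Si](C(C)C)(C(C)C)C(C)C | intermediate
6 | (R)-4-benzyl-1,3-oxazolidin-2-one | O=C1N[C@H](Cc2ccccc2)CO1 | starting material
7 | mixed anhydride of 5 with pivalic acid (not isolated) | CC(C)(C)C(=O)OC(=O)Cc1ccc(OC)cc1O[Si](C(C)C)(C(C)C)C(C)C | intermediate
8 | (R)-4-benzyl-3-{[4-methoxy-2-(triisopropylsilyloxy)phenyl]acetyl}-1,3-oxazolidin-2-one | COc1ccc(CC(=O)N2[C@H](Cc3ccccc3)COC2=O)c(O[Si](C(C)C)(C(C)C)C(C)C)c1 | intermediate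
9 | 5-bromo-2-hydroxy-4-methoxybenzaldehyde | COc1cc(O)c(C=O)cc1Br | starting material
10 | 2-(benzyloxy)-5-bromo-4-methoxybenzaldehyde | COc1cc(OCc2ccccc2)c(C=O)cc1Br | intermediate
11 | N-{2-[2-(benzyloxy)-5-bromo-4-methoxyphenyl]-1-tosylvinyl}formamide (not isolated) | O=CNC(=Cc1cc(Br)c(OC)cc1OCc1ccccc1)S(=O)(=O)c1ccc(C)cc1 | intermediate
12 | [2-(benzyloxy)-5-bromo-4-methoxyphenyl]acetonitrile | N#CCc1cc(Br)c(OC)cc1OCc1ccccc1 | intermediate
13 | 4-(benzyloxy)-2-hydroxybenzaldehyde | O=Cc1ccc(OCc2ccccc2)cc1O | starting material
14 | 7-(benzyloxy)-3-[2-(benzyloxy)-5-bromo-4-methoxyphenyl]-2H-chromen-2-imine (not isolated) | N=C1Oc2cc(OCc3ccccc3)ccc2C=C1c1cc(Br)c(OC)cc1OCc1ccccc1 | intermediate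
15 | 7-(benzyloxy)-3-[2-(benzyloxy)-5-bromo-4-methoxyphenyl]-2H-chromen-2-one | O=C1Oc2cc(OCc3ccccc3)ccc2C=C1c1cc(Br)c(OC)cc1OCc1ccccc1 | intermediate
16 | 5-(benzyloxy)-2-{(Z)-2-[2-(benzyloxy)-5-bromo-4-methoxyphenyl]-3-hydroxyprop-1-en-1-yl}phenol | OC/C(=C\c1ccc(OCc2ccccc2)cc1O)c1cc(Br)c(OC)cc1OCc1ccccc1 | intermediate
17 | 7-(benzyloxy)-3-[2-(benzyloxy)-5-bromo-4-methoxyphenyl]-2H-chromene | COc1cc(OCc2ccccc2)c(C2=Cc3ccc(OCc4ccccc4)cc3OC2)cc1Br | intermediate
18 | (3S)-7-(benzyloxy)-3-[2-(benzyloxy)-5-bromo-4-methoxyphenyl]chroman | COc1cc(OCc2ccccc2)c([C@H]2COc3cc(OCc4ccccc4)ccc3C2)cc1Br | intermediate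
19 | {4-(benzyloxy)-5-[(3S)-7-(benzyloxy)chroman-3-yl]-2-methoxyphenyl}lithium (not isolated) | [Li]c1cc([C@H]2COc3cc(OCc4ccccc4)ccc3C2)c(OCc2ccccc2)cc1OC | intermediate
20 | 4-(benzyloxy)-5-[(3S)-7-(benzyloxy)chroman-3-yl]-2-methoxybenzaldehyde | COc1cc(OCc2ccccc2)c([C@H]2COc3cc(OCc4ccccc4)ccc3C2)cc1C=O | intermediate
21 | (Z)-dibutylboron enolate of 8 (not isolated) | CCCCB(CCCC)O/C(=C\c1ccc(OC)cc1O[Si](C(C)C)(C(C)C)C(C)C)N1[C@H](Cc2ccccc2)COC1=O | intermediate
22 | (4R)-4-benzyl-3-[(2R,3R)-3-{4-(benzyloxy)-5-[(3S)-7-(benzyloxy)chroman-3-yl]-2-methoxyphenyl}-3-hydroxy-2-[4-methoxy-2-(triisopropylsilyloxy)phenyl]propanoyl]-1,3-oxazolidin-2-one | COc1ccc([C@H]([C@@H](O)c2cc([C@H]3COc4cc(OCc5ccccc5)ccc4C3)c(OCc3ccccc3)cc2OC)C(=O)N2[C@H](Cc3ccccc3)COC2=O)c(O[Si](C(C)C)(C(C)C)C(C)C)c1 | intermediate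
23 | (1R,2S)-1-{4-(benzyloxy)-5-[(3S)-7-(benzyloxy)chroman-3-yl]-2-methoxyphenyl}-2-[4-methoxy-2-(triisopropylsilyloxy)phenyl]propane-1,3-diol | COc1ccc([C@@H](CO)[C@@H](O)c2cc([C@H]3COc4cc(OCc5ccccc5)ccc4C3)c(OCc3ccccc3)cc2OC)c(O[Si](C(C)C)(C(C)C)C(C)C)c1 | intermediate
24 | 3-(benzyloxy)phenol | Oc1cccc(OCc2ccccc2)c1 | starting material
25 | (1R,2S)-3-[3-(benzyloxy)phenoxy]-1-{4-(benzyloxy)-5-[(3S)-7-(benzyloxy)chroman-3-yl]-2-methoxyphenyl}-2-[4-methoxy-2-(triisopropylsilyloxy)phenyl]propan-1-ol | COc1ccc([C@@H](COc2cccc(OCc3ccccc3)c2)[C@@H](O)c2cc([C@H]3COc4cc(OCc5ccccc5)ccc4C3)c(OCc3ccccc3)cc2OC)c(O[Si](C(C)C)(C(C)C)C(C)C)c1 | intermediate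
26 | C4 benzylic cation derived from 25 (not isolated) | COc1ccc([C@@H](COc2cccc(OCc3ccccc3)c2)[CH+]c2cc([C@H]3COc4cc(OCc5ccccc5)ccc4C3)c(OCc3ccccc3)cc2OC)c(O[Si](C(C)C)(C(C)C)C(C)C)c1 | intermediate
27 | (3S,4R)-7-(benzyloxy)-4-{4-(benzyloxy)-5-[(3S)-7-(benzyloxy)chroman-3-yl]-2-methoxyphenyl}-3-[4-methoxy-2-(triisopropylsilyloxy)phenyl]chroman | COc1ccc([C@H]2COc3cc(OCc4ccccc4)ccc3[C@@H]2c2cc([C@H]3COc4cc(OCc5ccccc5)ccc4C3)c(OCc3ccccc3)cc2OC)c(O[Si](C(C)C)(C(C)C)C(C)C)c1 | intermediate
28 | 2-[(3S,4R)-7-(benzyloxy)-4-{4-(benzyloxy)-5-[(3S)-7-(benzyloxy)chroman-3-yl]-2-methoxyphenyl}chroman-3-yl]-5-methoxyphenol | COc1ccc([C@H]2COc3cc(OCc4ccccc4)ccc3[C@@H]2c2cc([C@H]3COc4cc(OCc5ccccc5)ccc4C3)c(OCc3ccccc3)cc2OC)c(O)c1 | intermediate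
29 | (3S,4R)-4-{4-hydroxy-5-[(3S)-7-hydroxychroman-3-yl]-2-methoxyphenyl}-3-(2-hydroxy-4-methoxyphenyl)chroman-7-ol | COc1ccc([C@H]2COc3cc(O)ccc3[C@@H]2c2cc([C@H]3COc4cc(O)ccc4C3)c(O)cc2OC)c(O)c1 | target

## Step count and least certain steps

Total step count: 17. Longest linear sequence: 13 steps (steps 5 to 17, from 9 to 29).

Step 15 (key step). The likeliest failure is incomplete relay of C3 to C4: the planar, long-lived cation can be attacked on either face, and the two transition states differ only in whether ring D is pseudo-equatorial or pseudo-axial, so some cis isomer may form. Slow closure would also allow proton loss from C3. The fallback corrects C4 thermodynamically instead of kinetically. It sets out from 25: the closure is run as planned, and the resulting mixture of 27 with its C4 epimer, the cis-(3S,4S) silyl ether F1, is desilylated as in step 16 to 28 and the cis phenol F2. The mixture is then treated with KCH2S(O)CH3 (from KH) in DMSO at rt. This removes the doubly benzylic C4–H reversibly, which is far more acidic than the singly benzylic C3–H and C3'–H, and lets the material settle as the trans isomer, as is known for cis-3,4-diarylchromans. The fallback comes back to the route at 28.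

Step 10. Facial discrimination may be poor because the ortho benzyloxy group twists the aryl ring out of the alkene plane and changes how the substrate sits in the catalyst pocket. The fallback moves the hydrogenation to the open-chain stage, where the free hydroxyl can direct the metal. It sets out from 16: hydroxyl-directed asymmetric hydrogenation of the allylic alcohol with Ru(OAc)2[(S)-BINAP] and H2 in MeOH (ligand enantiomer chosen for the S product) would give the saturated (S)-diol F3, and Mitsunobu closure (PPh3, DIAD, THF) of its phenol onto the primary alcohol comes back to the route at 18.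

Step 12. The addition may stall or revert (retro-aldol), because both the enolate, which is aryl-stabilised and has an ortho silyloxy group, and the aldehyde, which is electron-rich and has an ortho methoxy group, are hindered and unreactive. The very electron-rich carbinol may also dehydrate on work-up. The fallback makes C3 by enolate hydroxymethylation and brings ring D in as the nucleophile. It sets out from 8 and runs as follows.
- Hydroxymethylation of the titanium enolate of 8 (TiCl4, i-Pr2NEt, s-trioxane, CH2Cl2, 0 °C) would give the (2S)-hydroxymethyl imide F4, with the same auxiliary now controlling the opposite role of the two carbons.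
- Transamination (AlMe3, MeONHMe·HCl, CH2Cl2) would give the β-hydroxy Weinreb amide F5, whose α-hydrogen is less acidic than that of the imide.
- Mitsunobu etherification with 24 would give the aryl ether Weinreb amide F6.
- Addition of aryllithium 19 (from 18, as in step 11) at −78 °C would give the ketone F7.
- Immediate reduction (NaBH4, CeCl3, MeOH/THF, −78 °C) comes back to the route at 25, accompanied by its C4 epimer F8; both ionise to the same cation in step 15.

This path is two steps longer and passes through a ketone that can epimerise or eliminate aryloxide, which is why it is held in reserve.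

Step 14. The redox condensation may engage the secondary benzylic hydroxyl, either directly or through a cyclic phosphorane of the 1,3-diol, which would lead to etherification or ionisation at C4. The fallback replaces the redox condensation by a two-stage displacement. It sets out from 23: selective sulfonylation of the primary hydroxyl (TsCl, pyridine, CH2Cl2, 0 °C) would give the primary tosylate F9, and displacement with the pre-formed sodium salt of 24 (NaH, DMF, rt; one equivalent, so that the benzylic hydroxyl is not deprotonated) comes back to the route at 25.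

## Further compounds

F1 | step 15 | (3S,4S)-7-(benzyloxy)-4-{4-(benzyloxy)-5-[(3S)-7-(benzyloxy)chroman-3-yl]-2-methoxyphenyl}-3-[4-methoxy-2-(triisopropylsilyloxy)phenyl]chroman | COc1ccc([C@H]2COc3cc(OCc4ccccc4)ccc3[C@H]2c2cc([C@H]3COc4cc(OCc5ccccc5)ccc4C3)c(OCc3ccccc3)cc2OC)c(O[Si](C(C)C)(C(C)C)C(C)C)c1
F2 | step 15 | 2-[(3S,4S)-7-(benzyloxy)-4-{4-(benzyloxy)-5-[(3S)-7-(benzyloxy)chroman-3-yl]-2-methoxyphenyl}chroman-3-yl]-5-methoxyphenol | COc1ccc([C@H]2COc3cc(OCc4ccccc4)ccc3[C@H]2c2cc([C@H]3COc4cc(OCc5ccccc5)ccc4C3)c(OCc3ccccc3)cc2OC)c(O)c1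
F3 | step 10 | 5-(benzyloxy)-2-{(2S)-2-[2-(benzyloxy)-5-bromo-4-methoxyphenyl]-3-hydroxypropyl}phenol | OC[C@@H](Cc1ccc(OCc2ccccc2)cc1O)c1cc(Br)c(OC)cc1OCc1ccccc1
F4 | step 12 | (4R)-4-benzyl-3-{(2S)-3-hydroxy-2-[4-methoxy-2-(triisopropylsilyloxy)phenyl]propanoyl}-1,3-oxazolidin-2-one | COc1ccc([C@@H](CO)C(=O)N2[C@H](Cc3ccccc3)COC2=O)c(O[Si](C(C)C)(C(C)C)C(C)C)c1
F5 | step 12 | (2S)-3-hydroxy-N-methoxy-2-[4-methoxy-2-(triisopropylsilyloxy)phenyl]-N-methylpropanamide | COc1ccc([C@@H](CO)C(=O)N(C)OC)c(O[Si](C(C)C)(C(C)C)C(C)C)c1
F6 | step 12 | (2S)-3-[3-(benzyloxy)phenoxy]-N-methoxy-2-[4-methoxy-2-(triisopropylsilyloxy)phenyl]-N-methylpropanamide | COc1ccc([C@@H](COc2cccc(OCc3ccccc3)c2)C(=O)N(C)OC)c(O[Si](C(C)C)(C(C)C)C(C)C)c1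
F7 | step 12 | (2S)-3-[3-(benzyloxy)phenoxy]-1-{4-(benzyloxy)-5-[(3S)-7-(benzyloxy)chroman-3-yl]-2-methoxyphenyl}-2-[4-methoxy-2-(triisopropylsilyloxy)phenyl]propan-1-one | COc1ccc([C@@H](COc2cccc(OCc3ccccc3)c2)C(=O)c2cc([C@H]3COc4cc(OCc5ccccc5)ccc4C3)c(OCc3ccccc3)cc2OC)c(O[Si](C(C)C)(C(C)C)C(C)C)c1
F8 | step 12 | (1S,2S)-3-[3-(benzyloxy)phenoxy]-1-{4-(benzyloxy)-5-[(3S)-7-(benzyloxy)chroman-3-yl]-2-methoxyphenyl}-2-[4-methoxy-2-(triisopropylsilyloxy)phenyl]propan-1-ol | COc1ccc([C@@H](COc2cccc(OCc3ccccc3)c2)[C@H](O)c2cc([C@H]3COc4cc(OCc5ccccc5)ccc4C3)c(OCc3ccccc3)cc2OC)c(O[Si](C(C)C)(C(C)C)C(C)C)c1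
F9 | step 14 | (2S,3R)-3-{4-(benzyloxy)-5-[(3S)-7-(benzyloxy)chroman-3-yl]-2-methoxyphenyl}-3-hydroxy-2-[4-methoxy-2-(triisopropylsilyloxy)phenyl]propyl 4-methylbenzenesulfonate | COc1ccc([C@@H](COS(=O)(=O)c2ccc(C)cc2)[C@@H](O)c2cc([C@H]3COc4cc(OCc5ccccc5)ccc4C3)c(OCc3ccccc3)cc2OC)c(O[Si](C(C)C)(C(C)C)C(C)C)c1
A1 | alternative 1 | trans-7-(benzyloxy)-4-{4-(benzyloxy)-5-[(3S)-7-(benzyloxy)chroman-3-yl]-2-methoxyphenyl}-3-[2-(benzyloxy)-4-methoxyphenyl]chroman-2-ol | COc1ccc([C@H]2C(O)Oc3cc(OCc4ccccc4)ccc3[C@@H]2c2cc([C@H]3COc4cc(OCc5ccccc5)ccc4C3)c(OCc3ccccc3)cc2OC)c(OCc2ccccc2)c1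
A2 | alternative 1 | 5-(benzyloxy)-2-[{4-(benzyloxy)-5-[(3S)-7-(benzyloxy)chroman-3-yl]-2-methoxyphenyl}(tosyl)methyl]phenol | Cc1ccc(S(=O)(=O)C(c2ccc(OCc3ccccc3)cc2O)c2cc([C@H]3COc4cc(OCc5ccccc5)ccc4C3)c(OCc3ccccc3)cc2OC)cc1
A3 | alternative 1 | o-quinone methide: 3-(benzyloxy)-6-{4-(benzyloxy)-5-[(3S)-7-(benzyloxy)chroman-3-yl]-2-methoxybenzylidene}cyclohexa-2,4-dien-1-one | O=C1C=C(OCc2ccccc2)C=CC1=Cc1cc([C@H]2COc3cc(OCc4ccccc4)ccc3C2)c(OCc2ccccc2)cc1OC
A4 | alternative 1 | [2-(benzyloxy)-4-methoxyphenyl]acetaldehyde | O=CCc1ccc(OC)cc1OCc1ccccc1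
A5 | alternative 2 | trans-7-(benzyloxy)-4-[4-(benzyloxy)-2-bromophenyl]-3-[2-(benzyloxy)-4-methoxyphenyl]chroman | COc1ccc([C@H]2COc3cc(OCc4ccccc4)ccc3[C@@H]2c2ccc(OCc3ccccc3)cc2Br)c(OCc2ccccc2)c1
A6 | alternative 2 | 3,3-bis[4-(benzyloxy)-2-bromophenyl]-2-[2-(benzyloxy)-4-methoxyphenyl]propan-1-ol (single C2 enantiomer) | COc1ccc([C@@H](CO)C(c2ccc(OCc3ccccc3)cc2Br)c2ccc(OCc3ccccc3)cc2Br)c(OCc2ccccc2)c1
A7 | alternative 3 | 5-(benzyloxy)... tri-O-benzyl target with free D4 hydroxyl: 2-[(3S)-7-(benzyloxy)chroman-3-yl]-4-{(3S,4R)-7-(benzyloxy)-3-[2-(benzyloxy)-4-methoxyphenyl]chroman-4-yl}-5-methoxyphenol | COc1ccc([C@H]2COc3cc(OCc4ccccc4)ccc3[C@@H]2c2cc([C@H]3COc4cc(OCc5ccccc5)ccc4C3)c(O)cc2OC)c(OCc2ccccc2)c1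
A8 | alternative 3 | (E)-4-[(3S)-7-(benzyloxy)chroman-3-yl]-1-{trans-7-(benzyloxy)-3-[2-(benzyloxy)-4-methoxyphenyl]chroman-4-yl}-1-diazobut-3-en-2-one | [N-]=[N+]=C(C(=O)/C=C/[C@H]1COc2cc(OCc3ccccc3)ccc2C1)[C@H]1c2ccc(OCc3ccccc3)cc2OC[C@@H]1c1ccc(OC)cc1OCc1ccccc1
A9 | alternative 3 | methoxyacetylene | COC#C
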